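**Retrosynthetic overview**
1. Target 14 ⇐ allylic chloride 11 + prenol 12: the C3′–C4′ bond is made last, with the allyl chloride turned into a nucleophilic π-allyliridium that adds to prenal formed in situ; the catalyst sets C4′.
2. 11 ⇐ chloromethyl ketone 10 (methylenation) ⇐ 8: the C1 hydroxyl directs a transannular chloroetherification, and bromide then reopens the ether, setting C3 and C4 from C1.
3. 8 ⇐ hydroxy ester 7 (ester to chloromethyl ketone; the carbonyl also shields the C1–O bond during ether opening).
4. 7 ⇐ diene 6 by ring-closing metathesis; 6 ⇐ keto ester 4 + allylboronate 5 (catalytic asymmetric allylboration sets C1); 4 ⇐ 1 + 2.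
5. Ring order: the cyclohexene (only carbocycle) is closed in step 3; a 7-oxanorbornane oxygen bridge is formed and reopened within step 5.

Assumption: the facial sense of the catalyst-controlled step 7 is as written; if it proves opposite, the mirror-image catalyst is used with no other change.

**Step 1**
Reactants: 1 4-bromo-2-methylbut-1-ene; 2 diethyl oxalate
Product: 4 ethyl 5-methyl-2-oxohex-5-enoate, via homoallyl Grignard reagent 3 (not isolated)
Conditions: Mg, THF, rt; then add to 2 (2 equiv), THF, −78 °C; aq HCl
Reagents that add atoms: none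
Why: Grignard acylation with excess diethyl oxalate at −78 °C stops at the α-keto ester because the tetrahedral magnesium adduct survives until the quench; no stereocentre is formed.

**Step 2**
Reactants: 4 ethyl 5-methyl-2-oxohex-5-enoate; 5 4,4,5,5-tetramethyl-2-(prop-2-en-1-yl)-1,3,2-dioxaborolane
Product: 6 ethyl (2R)-2-hydroxy-5-methyl-2-(prop-2-en-1-yl)hex-5-enoate
Conditions: 5 (1.3 equiv), 2-[(3-tert-butyl-2-hydroxyphenyl)methylamino]-N,N,3-trimethylbutanamide (3 mol%, the antipode that gives 2R), NaOt-Bu (5 mol%), MeOH (1.5 equiv), toluene, 22 °C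
Reagents that add atoms: none
Why: Catalytic enantioselective allylboration of an α-keto ester: the boron-bound chiral aminophenol distinguishes the ester from the alkyl arm and delivers allyl to one ketone face, setting the tertiary carbinol (future C1) as R.

**Step 3**
Reactants: 6 ethyl (2R)-2-hydroxy-5-methyl-2-(prop-2-en-1-yl)hex-5-enoate
Product: 7 ethyl (1R)-1-hydroxy-4-methylcyclohex-3-ene-1-carboxylate
Conditions: second-generation Grubbs catalyst RuCl2(=CHPh)(PCy3)(H2IMes) (2 mol%), CH2Cl2 (0.01 M), 40 °C
Reagents that add atoms: none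
Why: Ring-closing metathesis of the monosubstituted and the 1,1-disubstituted alkene closes the trisubstituted cyclohexene with loss of ethene, leaving the carbinol stereocentre untouched so that C1 is R.

**Step 4**
Reactants: 7 ethyl (1R)-1-hydroxy-4-methylcyclohex-3-ene-1-carboxylate
Product: 8 2-chloro-1-[(1R)-1-hydroxy-4-methylcyclohex-3-en-1-yl]ethan-1-one
Conditions: MeLi (1.0 equiv), THF, −78 °C; ICH2Cl (1.6 equiv), then MeLi·LiBr (1.5 equiv) dropwise, −78 °C; AcOH, −78 °C
Reagents that add atoms: chloroiodomethane, ClCI
Why: Ester chloromethylation with a lithium carbenoid (Kowalski-type homologation): the hydroxyl is first masked as its lithium alkoxide, chloromethyllithium adds once because the tetrahedral adduct is stable at −78 °C, and C1 is not involved.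

**Step 5**
Reactants: 8 2-chloro-1-[(1R)-1-hydroxy-4-methylcyclohex-3-en-1-yl]ethan-1-one
Product: 10 1-[(1R,3S,4S)-4-bromo-3-chloro-1-hydroxy-4-methylcyclohexyl]-2-chloroethan-1-one, via bridged chloro ether 9 (not isolated)
Conditions: NCS (1.05 equiv), TsOH (5 mol%), CH2Cl2, 0 °C to rt, dark; then BBr3 (2.5 equiv), −78 to −30 °C; H2O
Reagents that add atoms: N-chlorosuccinimide, ClN1C(=O)CCC1=O; boron tribromide, BrB(Br)Br
Why: Proposed new method: chloronium formation on the ring alkene is productive only on the face anti to the C1 hydroxyl, which closes transannularly on the tertiary carbon (chloroetherification, as in 1,4-cineole-type ether formation) and so fixes Cl at C3 trans to the C1 oxygen, after which BBr3 re-ionises the tertiary C4–O bond (the C1–O bond is protected by the adjacent carbonyl) through the same chlorine-bridged cation and bromide is returned on the face the oxygen leaves, giving C4–Br with retention, trans to Cl and cis to the C1 hydroxyl; the closest known reactions are haloetherification of terpinen-4-ol-type alcohols and BBr3 cleavage of tertiary ethers with neighbouring-group participation.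

**Step 6**
Reactants: 10 1-[(1R,3S,4S)-4-bromo-3-chloro-1-hydroxy-4-methylcyclohexyl]-2-chloroethan-1-one
Product: 11 (1R,3S,4S)-4-bromo-3-chloro-1-(3-chloroprop-1-en-2-yl)-4-methylcyclohexan-1-ol
Conditions: Cp2TiMe2 (3 equiv), toluene/THF, 65 °C, dark
Reagents that add atoms: dimethyltitanocene, C[Ti](C)(C1C=CC=C1)C1C=CC=C1
Why: Petasis methylenation: thermally generated Cp2Ti=CH2 converts the hindered, base-sensitive α-chloro ketone into the 1,1-disubstituted alkene under neutral, non-Lewis-acidic conditions that spare the tertiary bromide, the secondary chloride and the free alcohol, with no stereocentre affected.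

**Step 7**
Reactants: 11 (1R,3S,4S)-4-bromo-3-chloro-1-(3-chloroprop-1-en-2-yl)-4-methylcyclohexan-1-ol; 12 3-methylbut-2-en-1-ol
Product: 14 (1R,3S,4S)-4-bromo-3-chloro-1-[(4S)-4-hydroxy-6-methylhepta-1,5-dien-2-yl]-4-methylcyclohexan-1-ol, via 3-methylbut-2-enal 13 (not isolated)
Conditions: 12 (3 equiv), [Ir(cod)Cl]2 (2.5 mol%), (S)-SEGPHOS [5,5′-bis(diphenylphosphino)-4,4′-bi-1,3-benzodioxole] (5 mol%), 4-cyano-3-nitrobenzoic acid (10 mol%), Cs2CO3 (1.2 equiv), THF, 50 °C, sealed tube
Reagents that add atoms: none
Why: Transfer-hydrogenative carbonyl allylation (Krische-type): oxidative addition of the allylic chloride, normally an electrophile, to low-valent iridium gives a nucleophilic π-allyliridium that adds to 3-methylbut-2-enal formed in situ by dehydrogenation of 12, and the chiral bisphosphine–cyclometallated nitrobenzoate iridium complex selects the aldehyde face in a closed chair transition state to set C4′ as S under catalyst control (the symmetric 2-substituted allyl unit removes any regiochemical issue).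

**Compound list**
1 | 4-bromo-2-methylbut-1-ene | C=C(C)CCBr | starting material
2 | diethyl oxalate | CCOC(=O)C(=O)OCC | starting material
3 | (3-methylbut-3-en-1-yl)magnesium bromide | C=C(C)CC[Mg]Br | intermediate
4 | ethyl 5-methyl-2-oxohex-5-enoate | CCOC(=O)C(=O)CCC(C)=C | intermediate
5 | 4,4,5,5-tetramethyl-2-(prop-2-en-1-yl)-1,3,2-dioxaborolane | C=CCB1OC(C)(C)C(C)(C)O1 | starting material
6 | ethyl (2R)-2-hydroxy-5-methyl-2-(prop-2-en-1-yl)hex-5-enoate | CCOC(=O)[C@](O)(CC=C)CCC(C)=C | intermediate
7 | ethyl (1R)-1-hydroxy-4-methylcyclohex-3-ene-1-carboxylate | CCOC(=O)[C@@]1(O)CCC(C)=CC1 | intermediate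
8 | 2-chloro-1-[(1R)-1-hydroxy-4-methylcyclohex-3-en-1-yl]ethan-1-one | ClCC(=O)[C@@]1(O)CCC(C)=CC1 | intermediate
9 | 2-chloro-1-[(1R,3S,4S)-3-chloro-4-methyl-7-oxabicyclo[2.2.1]heptan-1-yl]ethan-1-one (3-endo-chloro) | ClCC(=O)[C@@]1(O2)CC[C@@]2(C)[C@@H](Cl)C1 | intermediate
10 | 1-[(1R,3S,4S)-4-bromo-3-chloro-1-hydroxy-4-methylcyclohexyl]-2-chloroethan-1-one | ClCC(=O)[C@@]1(O)CC[C@](C)(Br)[C@@H](Cl)C1 | intermediate
11 | (1R,3S,4S)-4-bromo-3-chloro-1-(3-chloroprop-1-en-2-yl)-4-methylcyclohexan-1-ol | ClCC(=C)[C@@]1(O)CC[C@](C)(Br)[C@@H](Cl)C1 | intermediate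
12 | 3-methylbut-2-en-1-ol | CC(C)=CCO | starting material
13 | 3-methylbut-2-enal | CC(C)=CC=O | intermediate
14 | (1R,3S,4S)-4-bromo-3-chloro-1-[(4S)-4-hydroxy-6-methylhepta-1,5-dien-2-yl]-4-methylcyclohexan-1-ol | C=C(C[C@H](O)C=C(C)C)[C@@]1(O)CC[C@](C)(Br)[C@@H](Cl)C1 | target

**Step count and risk**
Total steps: 7. Longest linear sequence: 7 (from 1).

Most likely to fail, first: step 7. The hindered 2-substituted allyl chloride may ionise slowly. The tertiary alkoxide may bind iridium. Warm carbonate could re-close the cis-hydroxy bromide to the chloro ether or cause elimination. The enantioselectivity with this donor is untested. The fallback sets out from 11 and comes back at 14. Borylation of the allylic chloride with bis(pinacolato)diboron and Pd2(dba)3 (zerovalent palladium, DMSO, rt) gives (1R,3S,4S)-4-bromo-3-chloro-4-methyl-1-[3-(4,4,5,5-tetramethyl-1,3,2-dioxaborolan-2-yl)prop-1-en-2-yl]cyclohexan-1-ol F1. This allylboronate is then added to 3-methylbut-2-enal at −30 °C in toluene under catalysis by the 3,3′-bis(2,4,6-triisopropylphenyl)-1,1′-binaphthyl-2,2′-diyl hydrogen phosphate antipode that gives the 4′S alcohol. Here the polarity is reversed at boron in a separate step, and the carbinol is set by Brønsted-acid-catalysed allylboration, giving 14.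

Second: step 5. Chlorine may attack the alkene face syn to the hydroxyl and give allylic chlorides. BBr3 may cause elimination or erode the retention at C4. The fallback sets out from 8 and comes back at 10. Hydroxyl-directed epoxidation with VO(acac)2 and t-BuOOH gives the cis-epoxy alcohol 2-chloro-1-[(1R,3R,6S)-3-hydroxy-6-methyl-7-oxabicyclo[4.1.0]heptan-3-yl]ethan-1-one F2. Li2CuCl4 in THF opens it by backside attack at the less substituted carbon, giving the trans-chlorohydrin 2-chloro-1-[(1R,3S,4S)-3-chloro-1,4-dihydroxy-4-methylcyclohexyl]ethan-1-one F3. HBr in acetic acid at 0 °C then replaces the tertiary C4 hydroxyl by bromide through the chlorine-bridged cation, with retention (possibly by way of 9), giving 10.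

Third: step 6. The ketone is flanked by a quaternary carbinol and a chloromethyl group, and the substrate must survive 65 °C as a titanium alkoxide. The fallback sets out from 10 and comes back at 11. Addition of Me3SiCH2MgCl premixed with CeCl3 (THF, −78 °C) gives 1-chloro-2-[(1R,3S,4S)-4-bromo-3-chloro-1-hydroxy-4-methylcyclohexyl]-3-(trimethylsilyl)propan-2-ol F4, as an inconsequential mixture at the new carbinol. Acid-promoted Peterson elimination (pyridinium p-toluenesulfonate or silica gel, CH2Cl2) then gives 11.

**Further compounds**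
F1 | step 7 | (1R,3S,4S)-4-bromo-3-chloro-4-methyl-1-[3-(4,4,5,5-tetramethyl-1,3,2-dioxaborolan-2-yl)prop-1-en-2-yl]cyclohexan-1-ol | C=C(CB1OC(C)(C)C(C)(C)O1)[C@@]1(O)CC[C@](C)(Br)[C@@H](Cl)C1
F2 | step 5 | 2-chloro-1-[(1R,3R,6S)-3-hydroxy-6-methyl-7-oxabicyclo[4.1.0]heptan-3-yl]ethan-1-one | ClCC(=O)[C@@]1(O)CC[C@]2(C)O[C@@H]2C1
F3 | step 5 | 2-chloro-1-[(1R,3S,4S)-3-chloro-1,4-dihydroxy-4-methylcyclohexyl]ethan-1-one | ClCC(=O)[C@@]1(O)CC[C@](C)(O)[C@@H](Cl)C1
F4 | step 6 | 1-chloro-2-[(1R,3S,4S)-4-bromo-3-chloro-1-hydroxy-4-methylcyclohexyl]-3-(trimethylsilyl)propan-2-ol | ClCC(O)(C[Si](C)(C)C)[C@@]1(O)CC[C@](C)(Br)[C@@H](Cl)C1
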